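Decalin carbons carry drimane numbers (C4 gem-dimethyl carbon, C5/C10 ring fusion, C8 the methyl-bearing CH, C9 the alkylidene carbon, C11 the benzylic CH, C12 the C8 methyl); the arene runs C1′ (on C11) to C6′ (C3′ and C6′ sulfated, C4′ OH, C5′ CHO).
Endgame: the two sulfates go onto a hydroquinone whose C4′ oxygen is held as an allyl ether; the E-C9=C11 bond comes from E1 dehydration of the carbinol formed by adding a C1′ aryllithium to the C11 aldehyde of the decalin.
Key disconnection: ring B (C5–C6–C7–C8–C9–C10) is a Diels–Alder retron once a C6=C7 double bond is written in, so C8–C9 and C5–C10 are made together by an intramolecular [4+2] of an acyclic, achiral trienal (diene C5=C6–C7=C8, dienophile C9=C10 activated through C11=O as an iminium ion).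
Enabling feature: on ring B, H5 and H8 are cis, the ring fusion is trans and the C8 and C10 methyl groups are cis, which is the pattern an endo addition of an (E,E)-diene to an (E)-β-methyl enal gives; C1–C4 of ring A is a four-carbon tether from C5 to C10, and C6/C7 are unsubstituted, so the extra double bond is simply hydrogenated.
Ring order: rings A and B form in one operation (step 8); the arene is made separately from 2,5-dihydroxybenzaldehyde, and the trienal from isobutyronitrile (alkylation, Takai olefination/Suzuki coupling, alkyne carboalumination).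

Key step: step 8

Remark: the target is drawn as the free bis(hydrogen sulfate); it is assumed to be generated from its sodium salt by cold stoichiometric protonation and handled cold and without delay, since aryl hydrogen sulfates hydrolyse on standing.

Step 1
Reactants: 1 isobutyronitrile; 2 1-bromo-3-chloropropane
Product: 4 5-chloro-2,2-dimethylpentanenitrile, via lithiated isobutyronitrile 3 (not isolated)
Conditions: LiN(i-Pr)2, THF, −78 °C; 2, −78 °C → rt
Reagents that add atoms: none
Why: SN2 α-alkylation of the lithiated nitrile should occur only at the C–Br end of the dihalide because bromide is much the better leaving group at low temperature; no stereocentre is formed.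

Step 2
Reactants: 4 5-chloro-2,2-dimethylpentanenitrile
Product: 6 5-chloro-2,2-dimethylpentanal, via N-(diisobutylalumino)aldimine 5 (not isolated)
Conditions: i-Bu2AlH, CH2Cl2, −78 °C; aqueous potassium sodium tartrate, 0 °C
Reagents that add atoms: water, O
Why: Hydride reduction of a nitrile with i-Bu2AlH stops at the N-aluminated aldimine, which hydrolysis converts to the aldehyde; the quaternary α-carbon excludes enolisation, and no stereocentre is formed.

Step 3
Reactants: 6 5-chloro-2,2-dimethylpentanal
Product: 7 (E)-6-chloro-1-iodo-3,3-dimethylhex-1-ene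
Conditions: CrCl2, CHI3, THF, 0 °C → rt
Reagents that add atoms: iodoform, IC(I)I
Why: Takai olefination with the geminal dichromium reagent should give the E-vinyl iodide, E selectivity being highest for α-branched aldehydes, while the primary alkyl chloride is inert to divalent chromium.

Step 4
Reactants: 7 (E)-6-chloro-1-iodo-3,3-dimethylhex-1-ene; 8 (E)-prop-1-enylboronic acid
Product: 9 (2E,4E)-9-chloro-6,6-dimethylnona-2,4-diene
Conditions: Pd(PPh3)4 (5 mol%), aq. NaOH, THF, 50 °C
Reagents that add atoms: none
Why: Suzuki–Miyaura coupling proceeds with retention at both sp2 carbons and should give the E,E-diene, the primary alkyl chloride not undergoing oxidative addition to zerovalent palladium under these conditions.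

Step 5
Reactants: 9 (2E,4E)-9-chloro-6,6-dimethylnona-2,4-diene
Product: 10 (7E,9E)-6,6-dimethylundeca-7,9-dien-1-yne
Conditions: LiC≡CH·H2NCH2CH2NH2, DMSO, rt
Reagents that add atoms: lithium acetylide ethylenediamine complex, [Li]C#C.NCCN
Why: SN2 displacement of the primary chloride by acetylide in DMSO is a standard terminal-alkyne synthesis, and acetylide is too weak a base to deprotonate the allylic positions of the diene.

Step 6
Reactants: 10 (7E,9E)-6,6-dimethylundeca-7,9-dien-1-yne
Product: 12 (2E,8E,10E)-3,7,7-trimethyldodeca-2,8,10-trien-1-ol, via alkenyl(dimethyl)alane 11 (not isolated)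
Conditions: AlMe3 (2.5 equiv), Cp2ZrCl2 (0.25 equiv), CH2Cl2, 0 °C → rt; n-BuLi, THF, −78 °C; (CH2O)n, −78 °C → rt; H2O
Reagents that add atoms: trimethylaluminium, C[Al](C)C; paraformaldehyde, C=O
Why: Negishi zirconium-catalysed carboalumination adds methyl and aluminium syn across the terminal alkyne with methyl on the internal carbon, and the derived alanate traps formaldehyde with retention, which fixes the E-trisubstituted alkene while the internal diene is untouched.

Step 7
Reactants: 12 (2E,8E,10E)-3,7,7-trimethyldodeca-2,8,10-trien-1-ol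
Product: 13 (2E,8E,10E)-3,7,7-trimethyldodeca-2,8,10-trienal
Conditions: MnO2 (activated), CH2Cl2, rt
Reagents that add atoms: none
Why: Allylic oxidation with MnO2 is selective for the allylic alcohol and neutral, so the E-enal should form without E/Z isomerisation or attack on the diene.

Step 8
Reactants: 13 (2E,8E,10E)-3,7,7-trimethyldodeca-2,8,10-trienal
Product: 15 (1S,2S,4aS,8aS)-2,5,5,8a-tetramethyl-1,2,4a,5,6,7,8,8a-octahydronaphthalene-1-carbaldehyde, via iminium triflate 14 (not isolated)
Conditions: (2S,5S)-5-benzyl-2-tert-butyl-3-methylimidazolidin-4-one (20 mol%), CF3SO3H (20 mol%), MeCN/H2O 98:2, 5 °C → rt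
Reagents that add atoms: none
Why: Proposed new method: condensation of 13 with the imidazolidinone gives the E-iminium ion 14, whose lowered LUMO lets the tethered E,E-diene add across C9=C10 in an asynchronous, Michael-like [4+2] in which C5–C10 forms ahead of C8–C9; the closest known reaction type is the imidazolidinone-catalysed type 1 intramolecular Diels–Alder reaction of β-monosubstituted 2,7,9-decatrienals, extended here to a β,β-disubstituted enal, whose iminium activation toward β-attack is known from conjugate reductions and intramolecular Michael additions. Ring A closes through the C1–C4 tether in a chair-like arrangement when C5–C10 forms, and ring B closes as the cyclohexene of the [4+2] when C8–C9 forms. C10 is set by the catalyst: its benzyl arm should cover one face of the iminium so that C5 adds to the Re face of C10 (priorities C9 > C1 > CH3), the same sense as known β-additions to crotonaldehyde with this catalyst. C5, C8 and C9 follow from C10 by suprafacial addition through the endo transition state (iminium under the diene, tether exo), which turns the E,E-diene and E-enal geometries into H5 trans to the C10 methyl and the C8 methyl, C10 methyl and C9 formyl all cis. The step needs endo over exo selectivity (trans- over cis-fusion) and retention of the E-enal geometry; the first rests on the endo preference of iminium dienophiles together with the E geometry that places the tether exo, the second on low temperature and the triflate salt so that cycloaddition outruns dienamine-mediated E/Z exchange.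

Step 9
Reactants: 15 (1S,2S,4aS,8aS)-2,5,5,8a-tetramethyl-1,2,4a,5,6,7,8,8a-octahydronaphthalene-1-carbaldehyde
Product: 16 (1S,2S,4aS,8aS)-2,5,5,8a-tetramethyldecahydronaphthalene-1-carbaldehyde
Conditions: H2 (1 atm), palladium on carbon (Pd/C, 10%), EtOAc, rt
Reagents that add atoms: none
Why: Heterogeneous catalytic hydrogenation should saturate the only C=C (cis-disubstituted C6=C7) faster than it touches the hindered aliphatic aldehyde, and it is placed before the coupling so that neither the allyl ether nor the styrene ever meets hydrogen; no stereocentre is formed or altered.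

Step 10
Reactants: 17 2,5-dihydroxybenzaldehyde
Product: 18 2,5-bis(methoxymethoxy)benzaldehyde
Conditions: CH3OCH2Cl, i-Pr2NEt, CH2Cl2, 0 °C → rt
Reagents that add atoms: chloromethyl methyl ether, COCCl
Why: O-alkylation of both phenols gives methoxymethyl (MOM) ethers, chosen because they stabilise the later ortho-aryllithium by chelation and can be removed without protic acid.

Step 11
Reactants: 18 2,5-bis(methoxymethoxy)benzaldehyde
Product: 20 2,5-bis(methoxymethoxy)phenol, via aryl formate 19 (not isolated)
Conditions: mCPBA, CH2Cl2, 0 °C → rt; K2CO3 (cat.), MeOH, rt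
Reagents that add atoms: 3-chloroperoxybenzoic acid, OOC(=O)c1cccc(Cl)c1
Why: Dakin-type Baeyer–Villiger oxidation, in which the electron-rich aryl group migrates and the formate is methanolysed, creates the phenol oxygen that becomes the unsulfated C4′ oxygen.

Step 12
Reactants: 20 2,5-bis(methoxymethoxy)phenol
Product: 21 2-hydroxy-3,6-bis(methoxymethoxy)benzaldehyde
Conditions: MgCl2, Et3N, (CH2O)n, MeCN, reflux
Reagents that add atoms: paraformaldehyde, C=O
Why: Casnati–Skattebøl magnesium-mediated formylation occurs only ortho to the free phenol, and the single free ortho position is C5′, so the formyl group should enter between the C4′ and C6′ oxygens.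

Step 13
Reactants: 21 2-hydroxy-3,6-bis(methoxymethoxy)benzaldehyde
Product: 22 5-bromo-2-hydroxy-3,6-bis(methoxymethoxy)benzaldehyde
Conditions: NBS, MeCN, 0 °C
Reagents that add atoms: N-bromosuccinimide, BrN1C(=O)CCC1=O
Why: Electrophilic aromatic bromination should go para to the free hydroxyl (C1′), a position also ortho to the C6′ MOM ether and meta to the deactivating formyl group, whereas the other free position is para to the formyl group.

Step 14
Reactants: 22 5-bromo-2-hydroxy-3,6-bis(methoxymethoxy)benzaldehyde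
Product: 23 2-(allyloxy)-5-bromo-3,6-bis(methoxymethoxy)benzaldehyde
Conditions: allyl bromide, K2CO3, DMF, 50 °C
Reagents that add atoms: allyl bromide, C=CCBr
Why: Williamson etherification places an allyl group, cleavable later by zerovalent palladium under neutral conditions, on the one oxygen (C4′) that must be freed after sulfation.

Step 15
Reactants: 23 2-(allyloxy)-5-bromo-3,6-bis(methoxymethoxy)benzaldehyde; 16 (1S,2S,4aS,8aS)-2,5,5,8a-tetramethyldecahydronaphthalene-1-carbaldehyde
Product: 26 2-(allyloxy)-5-{hydroxy[(1S,2S,4aS,8aS)-2,5,5,8a-tetramethyldecahydronaphthalen-1-yl]methyl}-3,6-bis(methoxymethoxy)benzaldehyde (both C11 epimers), via lithium amino alkoxide 24 (not isolated), via aryllithium 25 (not isolated)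
Conditions: LiN(CH3)CH2CH2N(CH3)2 (from the amine and n-BuLi), THF, −20 °C; n-BuLi, −78 °C; 16, −78 → −20 °C; H2O
Reagents that add atoms: none
Why: In situ aldehyde protection by lithium amide addition gives an α-amino alkoxide inert to n-BuLi, bromine–lithium exchange then gives the MOM-chelated aryllithium for 1,2-addition to the neopentyl-type aldehyde, and aqueous work-up returns the formyl group; the new C11 carbinol centre forms as an epimer mixture of no consequence because step 16 removes it.

Step 16
Reactants: 26 2-(allyloxy)-5-{hydroxy[(1S,2S,4aS,8aS)-2,5,5,8a-tetramethyldecahydronaphthalen-1-yl]methyl}-3,6-bis(methoxymethoxy)benzaldehyde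
Product: 28 2-(allyloxy)-3,6-bis(methoxymethoxy)-5-{(E)-[(2S,4aS,8aS)-2,5,5,8a-tetramethyloctahydronaphthalen-1(2H)-ylidene]methyl}benzaldehyde, via benzylic mesylate 27 (not isolated)
Conditions: CH3SO2Cl, Et3N, CH2Cl2, 0 → 40 °C
Reagents that add atoms: none
Why: E1 dehydration: the mesylate of this ortho,para-dialkoxybenzylic alcohol ionises and loses its only β-hydrogen (H9), so both C11 epimers converge on the C9=C11 styrene, and the E isomer (aryl cis to C8) should form because allylic 1,3-strain with quaternary C10 disfavours the other rotamer of the cation, the C8 methyl staying axial.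

Step 17
Reactants: 28 2-(allyloxy)-3,6-bis(methoxymethoxy)-5-{(E)-[(2S,4aS,8aS)-2,5,5,8a-tetramethyloctahydronaphthalen-1(2H)-ylidene]methyl}benzaldehyde
Product: 30 2-(allyloxy)-3,6-dihydroxy-5-{(E)-[(2S,4aS,8aS)-2,5,5,8a-tetramethyloctahydronaphthalen-1(2H)-ylidene]methyl}benzaldehyde, via bis(trimethylsilyl) ether 29 (not isolated)
Conditions: Me3SiOSO2CF3, 2,2′-bipyridyl, CH2Cl2, 0 °C → rt; H2O; under argon
Reagents that add atoms: none
Why: Silyl triflate/bipyridyl cleavage converts aromatic MOM ethers to aryl silyl ethers under buffered, non-protic conditions and water then frees the phenols, which avoids the acid-promoted cyclisation of the C6′ phenol onto C9=C11 and leaves the allyl ether and aldehyde intact.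

Step 18
Reactants: 30 2-(allyloxy)-3,6-dihydroxy-5-{(E)-[(2S,4aS,8aS)-2,5,5,8a-tetramethyloctahydronaphthalen-1(2H)-ylidene]methyl}benzaldehyde
Product: 32 disodium 2-(allyloxy)-3-formyl-5-{(E)-[(2S,4aS,8aS)-2,5,5,8a-tetramethyloctahydronaphthalen-1(2H)-ylidene]methyl}-1,4-phenylene bis(sulfate), via bis(pyridinium) sulfate salt 31 (not isolated)
Conditions: SO3·pyridine (excess), pyridine, 50 °C, argon; aq. NaHCO3
Reagents that add atoms: sulfur trioxide pyridine complex, O=S(=O)=O.c1ccncc1; sodium hydrogen carbonate, [Na+].OC([O-])=O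
Why: O-sulfonation of phenols with SO3·pyridine should sulfate exactly the C3′ and C6′ hydroxyls because the C4′ oxygen is allylated, and the base-stable sulfate monoesters are isolated as the sodium salt.

Step 19
Reactants: 32 disodium 2-(allyloxy)-3-formyl-5-{(E)-[(2S,4aS,8aS)-2,5,5,8a-tetramethyloctahydronaphthalen-1(2H)-ylidene]methyl}-1,4-phenylene bis(sulfate)
Product: 34 3-formyl-2-hydroxy-5-{(E)-[(2S,4aS,8aS)-2,5,5,8a-tetramethyloctahydronaphthalen-1(2H)-ylidene]methyl}-1,4-phenylene bis(hydrogen sulfate), via trisodium salt 33 (not isolated)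
Conditions: Pd(PPh3)4 (5 mol%), 4-CH3C6H4SO2Na, MeOH/THF, rt; aq. HCl (3.0 equiv), 0 °C; C18 desalting
Reagents that add atoms: none
Why: Tsuji–Trost deallylation: zerovalent palladium ionises the aryl allyl ether (a salicylaldehyde-type phenoxide leaves well) and the sulfinate traps the allyl unit as a sulfone under neutral conditions that spare sulfate monoesters, aldehyde and alkene, after which cold stoichiometric protonation should give the free acid.

Compound list
1 | isobutyronitrile | CC(C)C#N | starting material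
2 | 1-bromo-3-chloropropane | ClCCCBr | starting material
3 | lithiated isobutyronitrile (N-lithio keteniminate) | CC(C)=C=N[Li] | intermediate
4 | 5-chloro-2,2-dimethylpentanenitrile | N#CC(C)(C)CCCCl | intermediate
5 | N-(diisobutylalumino)aldimine of 6 | CC(C)C[Al](CC(C)C)N=CC(C)(C)CCCCl | intermediate
6 | 5-chloro-2,2-dimethylpentanal | O=CC(C)(C)CCCCl | intermediate
7 | (E)-6-chloro-1-iodo-3,3-dimethylhex-1-ene | ClCCCC(C)(C)/C=C/I | intermediate
8 | (E)-prop-1-enylboronic acid | C/C=C/B(O)O | starting material
9 | (2E,4E)-9-chloro-6,6-dimethylnona-2,4-diene | C/C=C/C=C/C(C)(C)CCCCl | intermediate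
10 | (7E,9E)-6,6-dimethylundeca-7,9-dien-1-yne | C#CCCCC(C)(C)/C=C/C=C/C | intermediate
11 | dimethyl[(1E,7E,9E)-2,6,6-trimethylundeca-1,7,9-trienyl]alane | C[Al](C)/C=C(\C)CCCC(C)(C)/C=C/C=C/C | intermediate
12 | (2E,8E,10E)-3,7,7-trimethyldodeca-2,8,10-trien-1-ol | OC/C=C(\C)CCCC(C)(C)/C=C/C=C/C | intermediate
13 | (2E,8E,10E)-3,7,7-trimethyldodeca-2,8,10-trienal | O=C/C=C(\C)CCCC(C)(C)/C=C/C=C/C | intermediate
14 | iminium triflate from 13 and the (2S,5S)-imidazolidinone (E-enal geometry kept) | C/C=C/C=C/C(C)(C)CCC/C(C)=C/C=[N+]1[C@H](C(C)(C)C)N(C)C(=O)[C@@H]1Cc1ccccc1.[O-]S(=O)(=O)C(F)(F)F | intermediate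
15 | (1S,2S,4aS,8aS)-2,5,5,8a-tetramethyl-1,2,4a,5,6,7,8,8a-octahydronaphthalene-1-carbaldehyde (C6=C7 octalin; 5α-H, 8β-CH3, 9β-CHO, 10β-CH3) | C[C@H]1C=C[C@H]2C(C)(C)CCC[C@]2(C)[C@H]1C=O | intermediate
16 | (1S,2S,4aS,8aS)-2,5,5,8a-tetramethyldecahydronaphthalene-1-carbaldehyde | C[C@H]1CC[C@H]2C(C)(C)CCC[C@]2(C)[C@H]1C=O | intermediate
17 | 2,5-dihydroxybenzaldehyde | O=Cc1cc(O)ccc1O | starting material
18 | 2,5-bis(methoxymethoxy)benzaldehyde | O=Cc1cc(OCOC)ccc1OCOC | intermediate
19 | 2,5-bis(methoxymethoxy)phenyl formate | O=COc1cc(OCOC)ccc1OCOC | intermediate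
20 | 2,5-bis(methoxymethoxy)phenol | Oc1cc(OCOC)ccc1OCOC | intermediate
21 | 2-hydroxy-3,6-bis(methoxymethoxy)benzaldehyde | O=Cc1c(O)c(OCOC)ccc1OCOC | intermediate
22 | 5-bromo-2-hydroxy-3,6-bis(methoxymethoxy)benzaldehyde | O=Cc1c(O)c(OCOC)cc(Br)c1OCOC | intermediate
23 | 2-(allyloxy)-5-bromo-3,6-bis(methoxymethoxy)benzaldehyde | O=Cc1c(OCC=C)c(OCOC)cc(Br)c1OCOC | intermediate
24 | lithium α-amino alkoxide of 23 (adduct of LiN(CH3)CH2CH2N(CH3)2 to the formyl group) | [Li]OC(N(C)CCN(C)C)c1c(OCC=C)c(OCOC)cc(Br)c1OCOC | intermediate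
25 | C1′-lithio derivative of 24 (lithium in place of bromine) | [Li]OC(N(C)CCN(C)C)c1c(OCC=C)c(OCOC)cc([Li])c1OCOC | intermediate
26 | 2-(allyloxy)-5-{hydroxy[(1S,2S,4aS,8aS)-2,5,5,8a-tetramethyldecahydronaphthalen-1-yl]methyl}-3,6-bis(methoxymethoxy)benzaldehyde (both C11 epimers) | C[C@H]1CC[C@H]2C(C)(C)CCC[C@]2(C)[C@H]1C(O)c1cc(OCOC)c(OCC=C)c(C=O)c1OCOC | intermediate
27 | C11 methanesulfonate of 26 | C[C@H]1CC[C@H]2C(C)(C)CCC[C@]2(C)[C@H]1C(OS(C)(=O)=O)c1cc(OCOC)c(OCC=C)c(C=O)c1OCOC | intermediate
28 | 2-(allyloxy)-3,6-bis(methoxymethoxy)-5-{(E)-[(2S,4aS,8aS)-2,5,5,8a-tetramethyloctahydronaphthalen-1(2H)-ylidene]methyl}benzaldehyde | C[C@H]1CC[C@H]2C(C)(C)CCC[C@]2(C)/C1=C/c1cc(OCOC)c(OCC=C)c(C=O)c1OCOC | intermediate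
29 | 3′,6′-bis(trimethylsilyl) ether of 30 | C[C@H]1CC[C@H]2C(C)(C)CCC[C@]2(C)/C1=C/c1cc(O[Si](C)(C)C)c(OCC=C)c(C=O)c1O[Si](C)(C)C | intermediate
30 | 2-(allyloxy)-3,6-dihydroxy-5-{(E)-[(2S,4aS,8aS)-2,5,5,8a-tetramethyloctahydronaphthalen-1(2H)-ylidene]methyl}benzaldehyde | C[C@H]1CC[C@H]2C(C)(C)CCC[C@]2(C)/C1=C/c1cc(O)c(OCC=C)c(C=O)c1O | intermediate
31 | bis(pyridinium) salt of the 3′,6′-bis(sulfate) of 30 | C[C@H]1CC[C@H]2C(C)(C)CCC[C@]2(C)/C1=C/c1cc(OS(=O)(=O)[O-])c(OCC=C)c(C=O)c1OS(=O)(=O)[O-].c1cc[nH+]cc1.c1cc[nH+]cc1 | intermediate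
32 | disodium 2-(allyloxy)-3-formyl-5-{(E)-[(2S,4aS,8aS)-2,5,5,8a-tetramethyloctahydronaphthalen-1(2H)-ylidene]methyl}-1,4-phenylene bis(sulfate) | C[C@H]1CC[C@H]2C(C)(C)CCC[C@]2(C)/C1=C/c1cc(OS(=O)(=O)[O-])c(OCC=C)c(C=O)c1OS(=O)(=O)[O-].[Na+].[Na+] | intermediate
33 | trisodium salt of the target (C4′ phenoxide, two sulfates) | C[C@H]1CC[C@H]2C(C)(C)CCC[C@]2(C)/C1=C/c1cc(OS(=O)(=O)[O-])c([O-])c(C=O)c1OS(=O)(=O)[O-].[Na+].[Na+].[Na+] | intermediate
34 | 3-formyl-2-hydroxy-5-{(E)-[(2S,4aS,8aS)-2,5,5,8a-tetramethyloctahydronaphthalen-1(2H)-ylidene]methyl}-1,4-phenylene bis(hydrogen sulfate) (CNP0309628.1) | C[C@H]1CC[C@H]2C(C)(C)CCC[C@]2(C)/C1=C/c1cc(OS(=O)(=O)O)c(O)c(C=O)c1OS(=O)(=O)O | target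

Total step count: 19. Longest linear sequence: 14 steps (steps 1–9, then 15–19); the arene branch (steps 10–14) is 5 steps.

Steps most likely to fail

Step 8 (proposed new method). The hindered β,β-disubstituted iminium may react so slowly that dienamine formation scrambles the enal geometry and the exo or uncatalysed pathways compete, eroding trans-fusion and facial selectivity; the developing 1,3-diaxial contact between the axial C4 methyl and the C10 methyl adds to this. The fallback uses auxiliary-controlled, Lewis-acid-promoted intramolecular Diels–Alder chemistry, known for 2,7,9-decatrienoyl imides. It sets out from 13: Pinnick oxidation (NaClO2, NaH2PO4, 2-methyl-2-butene, t-BuOH/H2O) should give (2E,8E,10E)-3,7,7-trimethyldodeca-2,8,10-trienoic acid F1. Its mixed pivalic anhydride (pivaloyl chloride, Et3N) is acylated with lithiated (S)-4-benzyloxazolidin-2-one to give the trienoyl imide F2. Me2AlCl (CH2Cl2, −30 → 0 °C) then promotes cycloaddition of the chelated s-cis imide, with the diene adding anti to the benzyl group (the same C10 Re face) through the endo transition state, to give the octalin imide F3. LiBH4 (Et2O, MeOH, 0 °C) cleaves the auxiliary to the primary alcohol F4, and Dess–Martin periodinane oxidation returns to the route at 15.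

Step 15. Masking of the aryl aldehyde may be incomplete, so that the aryllithium attacks unprotected 23, or proton transfer from the hindered aldehyde 16 may compete with addition at its crowded formyl group. The fallback replaces transient masking by an isolated acetal. It sets out from 23: Me3SiOCH2CH2OSiMe3 with catalytic Me3SiOSO2CF3 (CH2Cl2, −78 °C) should give 2-[2-(allyloxy)-5-bromo-3,6-bis(methoxymethoxy)phenyl]-1,3-dioxolane F5. Bromine–lithium exchange (n-BuLi, THF, −78 °C) and addition to 16 give the carbinol acetal F6, CH3SO2Cl/Et3N dehydration gives the styrene acetal F7, and pyridinium p-toluenesulfonate in wet acetone hydrolyses the dioxolane, returning to the route at 28.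

Step 18. O-sulfonation may stall at the hindered, hydrogen-bonded C6′ hydroxyl, the hydroquinone may oxidise to the quinone under the basic conditions, and the polar salt may be lost on aqueous isolation. The fallback installs the sulfates as neutral, chromatographable diesters. It sets out from 30: ClSO2OCH2CCl3, Et3N and 4-(dimethylamino)pyridine in THF should give the bis(2,2,2-trichloroethyl sulfate) F8. Zn dust with HCO2NH4 in MeOH removes both trichloroethyl groups reductively to give the diammonium bis(sulfate) F9, and aqueous NaHCO3 with lyophilisation exchanges the cation, returning to the route at 32.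

Further compounds
F1 | step 8 | (2E,8E,10E)-3,7,7-trimethyldodeca-2,8,10-trienoic acid | OC(=O)/C=C(\C)CCCC(C)(C)/C=C/C=C/C
F2 | step 8 | (S)-4-benzyl-3-[(2E,8E,10E)-3,7,7-trimethyldodeca-2,8,10-trienoyl]oxazolidin-2-one | O=C(/C=C(\C)CCCC(C)(C)/C=C/C=C/C)N1[C@@H](Cc2ccccc2)COC1=O
F3 | step 8 | (S)-4-benzyl-3-{[(1S,2S,4aS,8aS)-2,5,5,8a-tetramethyl-1,2,4a,5,6,7,8,8a-octahydronaphthalen-1-yl]carbonyl}oxazolidin-2-one | C[C@H]1C=C[C@H]2C(C)(C)CCC[C@]2(C)[C@H]1C(=O)N1[C@@H](Cc2ccccc2)COC1=O
F4 | step 8 | [(1S,2S,4aS,8aS)-2,5,5,8a-tetramethyl-1,2,4a,5,6,7,8,8a-octahydronaphthalen-1-yl]methanol | C[C@H]1C=C[C@H]2C(C)(C)CCC[C@]2(C)[C@H]1CO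
F5 | step 15 | 2-[2-(allyloxy)-5-bromo-3,6-bis(methoxymethoxy)phenyl]-1,3-dioxolane | C=CCOc1c(OCOC)cc(Br)c(OCOC)c1C1OCCO1
F6 | step 15 | [4-(allyloxy)-3-(1,3-dioxolan-2-yl)-2,5-bis(methoxymethoxy)phenyl][(1S,2S,4aS,8aS)-2,5,5,8a-tetramethyldecahydronaphthalen-1-yl]methanol (both C11 epimers) | C[C@H]1CC[C@H]2C(C)(C)CCC[C@]2(C)[C@H]1C(O)c1cc(OCOC)c(OCC=C)c(C2OCCO2)c1OCOC
F7 | step 15 | 2-[2-(allyloxy)-3,6-bis(methoxymethoxy)-5-{(E)-[(2S,4aS,8aS)-2,5,5,8a-tetramethyloctahydronaphthalen-1(2H)-ylidene]methyl}phenyl]-1,3-dioxolane | C[C@H]1CC[C@H]2C(C)(C)CCC[C@]2(C)/C1=C/c1cc(OCOC)c(OCC=C)c(C2OCCO2)c1OCOC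
F8 | step 18 | 2-(allyloxy)-3-formyl-5-{(E)-[(2S,4aS,8aS)-2,5,5,8a-tetramethyloctahydronaphthalen-1(2H)-ylidene]methyl}-1,4-phenylene bis(2,2,2-trichloroethyl) bis(sulfate) | C[C@H]1CC[C@H]2C(C)(C)CCC[C@]2(C)/C1=C/c1cc(OS(=O)(=O)OCC(Cl)(Cl)Cl)c(OCC=C)c(C=O)c1OS(=O)(=O)OCC(Cl)(Cl)Cl
F9 | step 18 | diammonium 2-(allyloxy)-3-formyl-5-{(E)-[(2S,4aS,8aS)-2,5,5,8a-tetramethyloctahydronaphthalen-1(2H)-ylidene]methyl}-1,4-phenylene bis(sulfate) | C[C@H]1CC[C@H]2C(C)(C)CCC[C@]2(C)/C1=C/c1cc(OS(=O)(=O)[O-])c(OCC=C)c(C=O)c1OS(=O)(=O)[O-].[NH4+].[NH4+]
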